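**Plan**

- Chain positions C1–C18 are counted from the aryl ketone carbon. The 2,4,6-trihydroxyphenyl ketone is the tris-enol of a 2-acylcyclohexane-1,3,5-trione, that is, a tetraketide folded onto itself with the C18 acyl chain as starter; this lets the benzene ring be built from an open-chain methyl 3,5,7-trioxo ester.
- Retrosynthetic cuts, in order: the C9 O–Si bond; one ring C–C bond (acyl-bearing ring carbon to a neighbouring C–OH carbon); the bond from the C1 carbonyl to the future ring carbon (Weinreb amide plus methyl 3,5-dioxohexanoate trianion); C5–C6 (acetylide alkylation); C8–C9 (propargylation); C12=C13 (Wittig).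
- Forward: hexenyl ylide and (E)-4,4-dimethoxybut-2-enal give the C9–C18 trienal; propargylation, silylation, alkylation with an orthoester-masked 5-bromopentanoate and semi-hydrogenation give the C1–C18 ester; Weinreb amide, trianion acylation, ring closure (the only ring, penultimate step), desilylation.
- Stereochemistry: C9 (R) comes from a chiral phosphoric acid-catalysed allenylboration of the trienal. 15Z and 10E are bought in, 12Z comes from a lithium-free Wittig reaction, and 6Z from syn-hydrogenation of the alkyne.

Key step: step 12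

Assumption: (R)-TRIP is taken to direct the allenylboronate to the Re face of a 2-enal, as with aryl and alkenyl aldehydes; the C9 configuration would be checked by Mosher ester analysis at compound 9 and the antipodal acid used if the sense were reversed.

**Route**

Step 1
Reactants: 1 (Z)-hex-3-en-1-ol
Product: 2 (Z)-1-iodohex-3-ene
Conditions: PPh3, I2, imidazole, CH2Cl2, 0 °C → rt
Reagents that add atoms: iodine, II
Why: Appel-type iodination, in which iodide displaces the oxyphosphonium of a primary alcohol by SN2 without touching the Z-alkene.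

Step 2
Reactants: 2 (Z)-1-iodohex-3-ene
Product: 3 [(3Z)-hex-3-en-1-yl]triphenylphosphonium iodide
Conditions: PPh3, MeCN, reflux
Reagents that add atoms: triphenylphosphine, c1ccc(cc1)P(c1ccccc1)c1ccccc1
Why: Phosphonium salt formation by SN2 quaternisation of triphenylphosphine with an unhindered primary iodide.

Step 3
Reactants: 3 [(3Z)-hex-3-en-1-yl]triphenylphosphonium iodide, 4 (E)-4,4-dimethoxybut-2-enal
Product: 6 (2E,4Z,7Z)-1,1-dimethoxydeca-2,4,7-triene, via phosphorus ylide 5 (not isolated)
Conditions: NaHMDS, THF, −78 → 0 °C; then 4, −78 → −20 °C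
Reagents that add atoms: none
Why: Wittig olefination with a non-stabilised ylide under lithium-free conditions should give the new C12=C13 alkene Z through the kinetic cis-oxaphosphetane, while the E-alkene of the enal is carried over unchanged.

Step 4
Reactants: 6 (2E,4Z,7Z)-1,1-dimethoxydeca-2,4,7-triene
Product: 7 (2E,4Z,7Z)-deca-2,4,7-trienal
Conditions: Amberlyst-15, acetone/H2O, 0 °C, short contact, dark; used at once
Reagents that add atoms: water, O
Why: Acid-catalysed acetal hydrolysis of an allylic dimethyl acetal, run cold and briefly on a solid acid so that the 4Z-alkene of the dienal should not isomerise.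

Step 5
Reactants: 7 (2E,4Z,7Z)-deca-2,4,7-trienal, 8 allenylboronic acid pinacol ester
Product: 9 (4R,5E,7Z,10Z)-trideca-5,7,10-trien-1-yn-4-ol
Conditions: (R)-TRIP (10 mol %), 4 Å MS, toluene, −20 °C; aq. NaHCO3 work-up
Reagents that add atoms: none
Why: Chiral phosphoric acid-catalysed asymmetric propargylation (allenylboration) through a closed six-membered SE2′ transition state, in which the (R)-phosphate is hydrogen-bonded to a boronate oxygen and shields the Si face, so that the propargyl group is delivered to the Re face and the carbinol centre is formed R, γ-attack of the allene giving the homopropargylic and not the allenyl alcohol.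

Step 6
Reactants: 9 (4R,5E,7Z,10Z)-trideca-5,7,10-trien-1-yn-4-ol
Product: 10 tert-butyl{[(4R,5E,7Z,10Z)-trideca-5,7,10-trien-1-yn-4-yl]oxy}dimethylsilane
Conditions: TBSCl, imidazole, DMF, 0 °C → rt
Reagents that add atoms: tert-butyldimethylsilyl chloride, CC(C)(C)[Si](C)(C)Cl
Why: Imidazole-promoted silylation of a secondary alcohol under basic conditions, which should leave the ionisable dienyl carbinol and its configuration intact.

Step 7
Reactants: 11 5-bromopentanenitrile
Product: 13 5-bromo-1,1,1-trimethoxypentane, via imidate hydrochloride 12 (not isolated)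
Conditions: HCl (g), MeOH (1.1 equiv), Et2O, 0 °C; then MeOH, hexane, rt
Reagents that add atoms: methanol, CO
Why: Pinner reaction, in which the nitrile is converted to the imidate salt and this is methanolysed to the trimethyl orthoester while the primary bromide stays untouched under anhydrous acid.

Step 8
Reactants: 10 tert-butyl{[(4R,5E,7Z,10Z)-trideca-5,7,10-trien-1-yn-4-yl]oxy}dimethylsilane, 13 5-bromo-1,1,1-trimethoxypentane
Product: 16 methyl (9R,10E,12Z,15Z)-9-[(tert-butyldimethylsilyl)oxy]octadeca-10,12,15-trien-6-ynoate, via lithium acetylide 14 (not isolated), via trimethyl orthoester 15 (not isolated)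
Conditions: n-BuLi (1.0 equiv), THF, −78 °C; 13, DMPU, −78 °C → rt; then 0.1 M aq. citric acid, THF, 0 °C
Reagents that add atoms: water, O
Why: SN2 alkylation of a lithium acetylide with a primary bromide in a dipolar cosolvent, the orthoester protecting the carboxyl carbon from acetylide addition and from lactonisation and then being hydrolysed to the methyl ester by dilute acid far faster than the silyl ether can be cleaved.

Step 9
Reactants: 16 methyl (9R,10E,12Z,15Z)-9-[(tert-butyldimethylsilyl)oxy]octadeca-10,12,15-trien-6-ynoate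
Product: 17 methyl (6Z,9R,10E,12Z,15Z)-9-[(tert-butyldimethylsilyl)oxy]octadeca-6,10,12,15-tetraenoate
Conditions: H2 (1 atm), Lindlar catalyst, quinoline, EtOAc/hexane, 0 °C → rt, stopped at 1 equiv uptake
Reagents that add atoms: none
Why: Lindlar semi-hydrogenation, in which the alkyne binds to the poisoned palladium more strongly than any of the alkenes and takes up one equivalent of hydrogen by syn addition to give the 6Z-alkene.

Step 10
Reactants: 17 methyl (6Z,9R,10E,12Z,15Z)-9-[(tert-butyldimethylsilyl)oxy]octadeca-6,10,12,15-tetraenoate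
Product: 18 (6Z,9R,10E,12Z,15Z)-9-[(tert-butyldimethylsilyl)oxy]-N-methoxy-N-methyloctadeca-6,10,12,15-tetraenamide
Conditions: MeNH(OMe)·HCl, i-PrMgCl, THF, −20 → 0 °C
Reagents that add atoms: N,O-dimethylhydroxylamine hydrochloride, CNOC.Cl
Why: Weinreb amide formation by aminolysis of the methyl ester with the chloromagnesium amide of N,O-dimethylhydroxylamine, conditions too mild to deprotonate the bis-allylic position or disturb the silyl ether.

Step 11
Reactants: 18 (6Z,9R,10E,12Z,15Z)-9-[(tert-butyldimethylsilyl)oxy]-N-methoxy-N-methyloctadeca-6,10,12,15-tetraenamide, 19 methyl 3,5-dioxohexanoate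
Product: 21 methyl (12Z,15R,16E,18Z,21Z)-15-[(tert-butyldimethylsilyl)oxy]-3,5,7-trioxotetracosa-12,16,18,21-tetraenoate, via trilithium trianion 20 (not isolated)
Conditions: 19 (2 equiv), LDA (6.1 equiv), THF, −78 → 0 °C; then 18, −78 → −20 °C; AcOH, −78 °C, pH 5 buffer work-up
Reagents that add atoms: none
Why: Claisen-type C-acylation of a β,δ-diketo ester polyanion, which reacts at its last-formed and most nucleophilic terminal carbon (C6), the chelated tetrahedral adduct of the Weinreb amide preventing a second addition and proton transfer to the product until the quench.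

Step 12
Reactants: 21 methyl (12Z,15R,16E,18Z,21Z)-15-[(tert-butyldimethylsilyl)oxy]-3,5,7-trioxotetracosa-12,16,18,21-tetraenoate
Product: 23 (6Z,9R,10E,12Z,15Z)-9-[(tert-butyldimethylsilyl)oxy]-1-(2,4,6-trihydroxyphenyl)octadeca-6,10,12,15-tetraen-1-one, via acylcyclohexanetrione 22 (not isolated)
Conditions: Mg(OMe)2 (8 equiv), MeOH, rt → 40 °C, Ar, dark; then cold aq. AcOH to pH 5
Reagents that add atoms: none
Why: Magnesium methoxide turns the triketo ester into a magnesium-chelated polyenolate whose C6 carbanion (between the C5 and C7 carbonyls) adds to the C1 ester carbonyl; loss of methoxide gives trione 22, which enolises three times to the aromatic triol and is thereby withdrawn from all equilibria. The closest known reaction type is the biomimetic intramolecular Claisen (Dieckmann-type) condensation by which 3,5,7-trioxoalkanoates and the related 6-(2-oxoalkyl)-4-hydroxy-2-pyrones are converted into acylphloroglucinols with magnesium alkoxides. The single ring closes by a 6-exo-trig acyl substitution that forms the C1–C6 bond, the carbocycle being C1–C6 of the ester chain with C7 (C1 of the target chain) left outside as the aryl ketone. No stereocentre is created, and the silyloxy-bearing C15 (C9 of the target) has no acidifying neighbour and is not touched. The step needs Claisen closure to win over aldol closure (C2 onto the C7 ketone, leading to a resorcylate) and over lactonisation to the pyrone; chelation holds the C5/C7 β-diketone as a non-electrophilic enolate so that the ester is the only acceptor, and in methanol any pyrone is reopened by methoxide and drained through the irreversible aromatisation. The base is mild and no Lewis or Brønsted acid is present, so the silylated dienyl carbinol and the skipped Z,Z-diene should pass unchanged.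

Step 13
Reactants: 23 (6Z,9R,10E,12Z,15Z)-9-[(tert-butyldimethylsilyl)oxy]-1-(2,4,6-trihydroxyphenyl)octadeca-6,10,12,15-tetraen-1-one
Product: 24 (6Z,9R,10E,12Z,15Z)-9-hydroxy-1-(2,4,6-trihydroxyphenyl)octadeca-6,10,12,15-tetraen-1-one
Conditions: TBAF/AcOH (1:1, 6 equiv), THF, 0 °C → rt; pH 5 phosphate work-up
Reagents that add atoms: none
Why: Fluoride-mediated desilylation buffered with acetic acid, which should cleave the Si–O bond without ionising the doubly allylic alcohol and without base-induced damage to the polyene or the phenols.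

**Compound list**

1 | (Z)-hex-3-en-1-ol | CC/C=C\CCO | starting material
2 | (Z)-1-iodohex-3-ene | CC/C=C\CCI | intermediate
3 | [(3Z)-hex-3-en-1-yl]triphenylphosphonium iodide | CC/C=C\CC[P+](c1ccccc1)(c1ccccc1)c1ccccc1.[I-] | intermediate
4 | (E)-4,4-dimethoxybut-2-enal | COC(OC)/C=C/C=O | starting material
5 | [(3Z)-hex-3-en-1-ylidene]triphenylphosphorane (ylide, not isolated) | CC/C=C\CC=P(c1ccccc1)(c1ccccc1)c1ccccc1 | intermediate
6 | (2E,4Z,7Z)-1,1-dimethoxydeca-2,4,7-triene | CC/C=C\C/C=C\C=C\C(OC)OC | intermediate
7 | (2E,4Z,7Z)-deca-2,4,7-trienal | CC/C=C\C/C=C\C=C\C=O | intermediate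
8 | allenylboronic acid pinacol ester (4,4,5,5-tetramethyl-2-(propa-1,2-dien-1-yl)-1,3,2-dioxaborolane) | C=C=CB1OC(C)(C)C(C)(C)O1 | starting material
9 | (4R,5E,7Z,10Z)-trideca-5,7,10-trien-1-yn-4-ol | CC/C=C\C/C=C\C=C\[C@H](O)CC#C | intermediate
10 | tert-butyl{[(4R,5E,7Z,10Z)-trideca-5,7,10-trien-1-yn-4-yl]oxy}dimethylsilane | CC/C=C\C/C=C\C=C\[C@H](O[Si](C)(C)C(C)(C)C)CC#C | intermediate
11 | 5-bromopentanenitrile | N#CCCCCBr | starting material
12 | methyl 5-bromopentanimidate hydrochloride (not isolated) | COC(=[NH2+])CCCCBr.[Cl-] | intermediate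
13 | 5-bromo-1,1,1-trimethoxypentane | COC(OC)(OC)CCCCBr | intermediate
14 | lithium acetylide of 10, {(4R,5E,7Z,10Z)-4-[(tert-butyldimethylsilyl)oxy]trideca-5,7,10-trien-1-yn-1-yl}lithium (not isolated) | CC/C=C\C/C=C\C=C\[C@H](O[Si](C)(C)C(C)(C)C)CC#C[Li] | intermediate
15 | tert-butyl{[(9R,10E,12Z,15Z)-1,1,1-trimethoxyoctadeca-10,12,15-trien-6-yn-9-yl]oxy}dimethylsilane, numbered from the orthoester carbon (not isolated) | CC/C=C\C/C=C\C=C\[C@H](O[Si](C)(C)C(C)(C)C)CC#CCCCCC(OC)(OC)OC | intermediate
16 | methyl (9R,10E,12Z,15Z)-9-[(tert-butyldimethylsilyl)oxy]octadeca-10,12,15-trien-6-ynoate | CC/C=C\C/C=C\C=C\[C@H](O[Si](C)(C)C(C)(C)C)CC#CCCCCC(=O)OC | intermediate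
17 | methyl (6Z,9R,10E,12Z,15Z)-9-[(tert-butyldimethylsilyl)oxy]octadeca-6,10,12,15-tetraenoate | CC/C=C\C/C=C\C=C\[C@H](O[Si](C)(C)C(C)(C)C)C/C=C\CCCCC(=O)OC | intermediate
18 | (6Z,9R,10E,12Z,15Z)-9-[(tert-butyldimethylsilyl)oxy]-N-methoxy-N-methyloctadeca-6,10,12,15-tetraenamide | CC/C=C\C/C=C\C=C\[C@H](O[Si](C)(C)C(C)(C)C)C/C=C\CCCCC(=O)N(C)OC | intermediate
19 | methyl 3,5-dioxohexanoate | CC(=O)CC(=O)CC(=O)OC | starting material
20 | trilithium tris-enolate (trianion) of methyl 3,5-dioxohexanoate (not isolated) | [Li+].[Li+].[Li+].C=C([O-])C=C([O-])C=C([O-])OC | intermediate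
21 | methyl (12Z,15R,16E,18Z,21Z)-15-[(tert-butyldimethylsilyl)oxy]-3,5,7-trioxotetracosa-12,16,18,21-tetraenoate | CC/C=C\C/C=C\C=C\[C@H](O[Si](C)(C)C(C)(C)C)C/C=C\CCCCC(=O)CC(=O)CC(=O)CC(=O)OC | intermediate
22 | 2-[(6Z,9R,10E,12Z,15Z)-9-[(tert-butyldimethylsilyl)oxy]octadeca-6,10,12,15-tetraenoyl]cyclohexane-1,3,5-trione (not isolated) | CC/C=C\C/C=C\C=C\[C@H](O[Si](C)(C)C(C)(C)C)C/C=C\CCCCC(=O)C1C(=O)CC(=O)CC1=O | intermediate
23 | (6Z,9R,10E,12Z,15Z)-9-[(tert-butyldimethylsilyl)oxy]-1-(2,4,6-trihydroxyphenyl)octadeca-6,10,12,15-tetraen-1-one | CC/C=C\C/C=C\C=C\[C@H](O[Si](C)(C)C(C)(C)C)C/C=C\CCCCC(=O)c1c(O)cc(O)cc1O | intermediate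
24 | (6Z,9R,10E,12Z,15Z)-9-hydroxy-1-(2,4,6-trihydroxyphenyl)octadeca-6,10,12,15-tetraen-1-one | CC/C=C\C/C=C\C=C\[C@H](O)C/C=C\CCCCC(=O)c1c(O)cc(O)cc1O | target

**Step count**

Total step count: 13. Longest linear sequence: 12 steps (steps 1–6 and 8–13, from 1 to 24); step 7 is a one-step side branch.

**Steps most likely to fail**

Step 12 (ring closure). The polyenolate may close in the aldol sense (C2 onto the C7 ketone) and aromatise to a resorcylate, may lactonise to the pyrone and stop there, or may lose the acyl chain by retro-Claisen attack of methoxide at C7. The fallback gives up ring construction and forms the aryl–acyl bond instead, still without any Lewis acid. It sets out from 18 and comes back at 24. Phloroglucinol F1 would be O-alkylated three times (SEMCl, i-Pr2NEt, CH2Cl2) to 1,3,5-tris{[2-(trimethylsilyl)ethoxy]methoxy}benzene F2. Directed ortho-lithiation (n-BuLi, THF, 0 °C) between two of the acetal oxygens would give the 2-lithio derivative F3, and its addition to Weinreb amide 18 (−78 → 0 °C) would give the protected aryl ketone F4. A single fluoride treatment (TBAF, THF/DMPU, 45 °C) would then remove the three SEM groups and the C9 silyl ether to give 24.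

Step 9 (semi-hydrogenation). Hydrogenation may run on past the alkene, or the conjugated diene may be hydrogenated (1,2 or 1,4) or isomerised from Z to E on the palladium surface, and the resulting isomers would be hard to separate. The fallback moves the semi-hydrogenation ahead of diene formation. It sets out from 4 and 8 and comes back at 17.
- Enal 4 would be propargylated with 8 under the conditions of step 5 (the acetal is not expected to ionise in dry toluene at −20 °C) to give (2E,4R)-1,1-dimethoxyhept-2-en-6-yn-4-ol F5, which would be silylated to its tert-butyldimethylsilyl ether F6.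
- Deprotonation to the lithium acetylide F7 and alkylation with 13 would give the orthoester F8, which the citric acid work-up would convert to methyl (9R,10E)-9-[(tert-butyldimethylsilyl)oxy]-12,12-dimethoxydodec-10-en-6-ynoate F9.
- Lindlar reduction, now with only one isolated E-alkene present, would give methyl (6Z,9R,10E)-9-[(tert-butyldimethylsilyl)oxy]-12,12-dimethoxydodeca-6,10-dienoate F10.
- Acetal hydrolysis (Amberlyst-15, wet acetone, 0 °C) would give methyl (6Z,9R,10E)-9-[(tert-butyldimethylsilyl)oxy]-12-oxododeca-6,10-dienoate F11, and a Z-selective Wittig reaction of this enal with ylide 5 (from 3, NaHMDS, THF, −78 °C) would install the 12Z,15Z unit last and give 17.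

Step 5 (asymmetric propargylation). The chiral phosphate may discriminate poorly between the faces of the extended, weakly electrophilic dienal, and the acid may promote 4Z → 4E isomerisation of the aldehyde during the long reaction time.

**Further compounds**

F1 | step 12 | phloroglucinol (benzene-1,3,5-triol) | Oc1cc(O)cc(O)c1
F2 | step 12 | 1,3,5-tris{[2-(trimethylsilyl)ethoxy]methoxy}benzene | C[Si](C)(C)CCOCOc1cc(OCOCC[Si](C)(C)C)cc(OCOCC[Si](C)(C)C)c1
F3 | step 12 | (2,4,6-tris{[2-(trimethylsilyl)ethoxy]methoxy}phenyl)lithium | [Li]c1c(OCOCC[Si](C)(C)C)cc(OCOCC[Si](C)(C)C)cc1OCOCC[Si](C)(C)C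
F4 | step 12 | (6Z,9R,10E,12Z,15Z)-9-[(tert-butyldimethylsilyl)oxy]-1-(2,4,6-tris{[2-(trimethylsilyl)ethoxy]methoxy}phenyl)octadeca-6,10,12,15-tetraen-1-one | CC/C=C\C/C=C\C=C\[C@H](O[Si](C)(C)C(C)(C)C)C/C=C\CCCCC(=O)c1c(OCOCC[Si](C)(C)C)cc(OCOCC[Si](C)(C)C)cc1OCOCC[Si](C)(C)C
F5 | step 9 | (2E,4R)-1,1-dimethoxyhept-2-en-6-yn-4-ol | COC(OC)/C=C/[C@H](O)CC#C
F6 | step 9 | tert-butyl{[(2E,4R)-1,1-dimethoxyhept-2-en-6-yn-4-yl]oxy}dimethylsilane | COC(OC)/C=C/[C@H](O[Si](C)(C)C(C)(C)C)CC#C
F7 | step 9 | lithium acetylide of F6 | COC(OC)/C=C/[C@H](O[Si](C)(C)C(C)(C)C)CC#C[Li]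
F8 | step 9 | tert-butyl{[(9R,10E)-1,1,1,12,12-pentamethoxydodec-10-en-6-yn-9-yl]oxy}dimethylsilane | COC(OC)/C=C/[C@H](O[Si](C)(C)C(C)(C)C)CC#CCCCCC(OC)(OC)OC
F9 | step 9 | methyl (9R,10E)-9-[(tert-butyldimethylsilyl)oxy]-12,12-dimethoxydodec-10-en-6-ynoate | COC(OC)/C=C/[C@H](O[Si](C)(C)C(C)(C)C)CC#CCCCCC(=O)OC
F10 | step 9 | methyl (6Z,9R,10E)-9-[(tert-butyldimethylsilyl)oxy]-12,12-dimethoxydodeca-6,10-dienoate | COC(OC)/C=C/[C@H](O[Si](C)(C)C(C)(C)C)C/C=C\CCCCC(=O)OC
F11 | step 9 | methyl (6Z,9R,10E)-9-[(tert-butyldimethylsilyl)oxy]-12-oxododeca-6,10-dienoate | O=C/C=C/[C@H](O[Si](C)(C)C(C)(C)C)C/C=C\CCCCC(=O)OC
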